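Germacranolide numbering is used (C10 bears ester carbon C14; C1 is the enoate CH; C8 carries the angelate; C6 the lactone oxygen). The ten-membered carbocycle C1–C10 is disconnected at C1–C2. Because C1 is the β-carbon of the C10=C1 enoate, this bond can be made as a C1=C2 olefin: ring-closing metathesis of an acyclic diene bearing a C10 vinyl ester and a C4 allyl group closes the ring in one operation, and base then moves the olefin into conjugation with C14, funnelling both C10 epimers and both olefin geometries into the single (E)-enoate. The precursor is an L-tartrate-derived dioxolane assembled by indium Barbier coupling, its C11=C13 acrylate masked as a sulfone.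

Key step: step 12

Remark: the numbering above is applied to the corresponding atoms of every intermediate (C2, C3 = ring CH2; C4 = carbon bearing the exocyclic methylene C15; C5 = carbinol carbon; C7 = ring-fusion carbon; C9 = CH2; C11–C13 = methylene-lactone carbons). The target is taken as drawn, (5S,6S,7R,8R), with C9 and C2 cis on the C1=C10 bond.

Step 1
Reactants: 1 dimethyl (4R,5R)-2,2-dimethyl-1,3-dioxolane-4,5-dicarboxylate
Product: 2 (4R,5R)-5-(methoxycarbonyl)-2,2-dimethyl-1,3-dioxolane-4-carboxylic acid
Conditions: KOH (1.0 equiv), MeOH, 0 to 23 °C; then aq. HCl to pH 3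
Reagents that add atoms: potassium hydroxide, [K+].[OH-]
Why: Ester hydrolysis of a C2-symmetric diester stops at the mono-acid because the carboxylate deactivates the second ester, which differentiates the future C4 and C7 ends without touching the two tartrate stereocenters (C5, C6).

Step 2
Reactants: 2 (4R,5R)-5-(methoxycarbonyl)-2,2-dimethyl-1,3-dioxolane-4-carboxylic acid; 3 allyltributylstannane
Product: 5 methyl (4R,5R)-5-(but-3-enoyl)-2,2-dimethyl-1,3-dioxolane-4-carboxylate, via acid chloride 4 (not isolated)
Conditions: (COCl)2, DMF (cat.), CH2Cl2, 0 to 23 °C; evaporate; 3, PdCl(CH2Ph)(PPh3)2 (2 mol%), THF, 23 to 45 °C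
Reagents that add atoms: oxalyl chloride, ClC(=O)C(=O)Cl (chlorine of 4)
Why: Acid chloride formation followed by a Stille-type acylation of the allylstannane gives the β,γ-unsaturated ketone under neutral conditions, so the C5 stereocenter, the skipped enone and the methyl ester are not exposed to base or to a hard nucleophile.

Step 3
Reactants: 5 methyl (4R,5R)-5-(but-3-enoyl)-2,2-dimethyl-1,3-dioxolane-4-carboxylate
Product: 6 methyl (4R,5S)-2,2-dimethyl-5-(penta-1,4-dien-2-yl)-1,3-dioxolane-4-carboxylate
Conditions: Tebbe reagent Cp2Ti(μ-Cl)(μ-CH2)AlMe2 (1.1 equiv), pyridine (cat.), THF/toluene, −40 to 0 °C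
Reagents that add atoms: Tebbe reagent, C[Al](C)C[Ti](Cl)(C1C=CC=C1)C1C=CC=C1
Why: Tebbe methylenation turns the enolizable ketone into the 1,1-disubstituted C4=C15 olefin without base (no epimerization at C5, no conjugation of the allyl group) and, with one equivalent at low temperature, faster than it attacks the ester.

Step 4
Reactants: 6 methyl (4R,5S)-2,2-dimethyl-5-(penta-1,4-dien-2-yl)-1,3-dioxolane-4-carboxylate
Product: 7 (4R,5S)-2,2-dimethyl-5-(penta-1,4-dien-2-yl)-1,3-dioxolane-4-carbaldehyde
Conditions: iBu2AlH (1.1 equiv), CH2Cl2, −78 °C; MeOH, then aq. potassium sodium tartrate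
Reagents that add atoms: none
Why: Partial reduction of the α-alkoxy ester stops at the aldehyde because the chelated aluminium hemiacetal survives at −78 °C until work-up, and the isolated olefins are inert to the hydride.

Step 5
Reactants: 7 (4R,5S)-2,2-dimethyl-5-(penta-1,4-dien-2-yl)-1,3-dioxolane-4-carbaldehyde; 8 methyl acrylate
Product: 9 methyl 2-{hydroxy[(4S,5S)-2,2-dimethyl-5-(penta-1,4-dien-2-yl)-1,3-dioxolan-4-yl]methyl}prop-2-enoate (both carbinol epimers)
Conditions: 8 (5 equiv), DABCO (1 equiv), MeOH, 23 °C, several days
Reagents that add atoms: none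
Why: The Morita–Baylis–Hillman reaction attaches C11–C13 to the C7 aldehyde; the new carbinol center is uncontrolled and need not be, since C7 becomes sp2 in step 6, and the trans-dioxolane is the thermodynamic epimer at C6.

Step 6
Reactants: 9 methyl 2-{hydroxy[(4S,5S)-2,2-dimethyl-5-(penta-1,4-dien-2-yl)-1,3-dioxolan-4-yl]methyl}prop-2-enoate
Product: 11 methyl (Z)-2-(bromomethyl)-3-[(4S,5S)-2,2-dimethyl-5-(penta-1,4-dien-2-yl)-1,3-dioxolan-4-yl]prop-2-enoate, via mesylate 10 (not isolated)
Conditions: MsCl, Et3N, CH2Cl2, −20 °C; then LiBr, THF/acetone, 0 to 23 °C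
Reagents that add atoms: methanesulfonyl chloride, CS(=O)(=O)Cl (mesyl group of 10); lithium bromide, [Li+].[Br-]
Why: Mesylation and SN2′ displacement by bromide transpose the allylic system to the thermodynamically preferred trisubstituted (Z)-2-(bromomethyl)enoate (ester trans to C6), the standard conversion of Morita–Baylis–Hillman adducts into allylic bromides.

Step 7
Reactants: 12 methyl (E)-but-2-enoate (methyl crotonate); 13 1-bromo-3-methylbut-2-ene (prenyl bromide)
Product: 15 methyl 2-ethenyl-5-methylhex-4-enoate (racemic), via lithium dienolate 14 (not isolated)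
Conditions: LiN(iPr)2, DMPU, THF, −78 °C; 13, −78 to −20 °C
Reagents that add atoms: lithium diisopropylamide, [Li+].CC(C)[N-]C(C)C (lithium of 14)
Why: Deconjugative α-alkylation: the lithium dienolate of the crotonate reacts with the allylic bromide at its α-carbon (SN2), giving the 2-vinyl ester whose stereocenter (C10) is deliberately left racemic because step 13 erases it.

Step 8
Reactants: 15 methyl 2-ethenyl-5-methylhex-4-enoate
Product: 17 methyl 2-ethenyl-4-oxobutanoate (racemic), via ozonide 16 (not isolated)
Conditions: O3 (dosed to the Sudan Red 7B end point), CH2Cl2, −78 °C; then PPh3, −78 to 23 °C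
Reagents that add atoms: ozone, [O-][O+]=O
Why: Ozonolysis with reductive work-up cleaves the electron-rich trisubstituted prenyl olefin much faster than the monosubstituted vinyl group next to the ester when ozone is dosed to an indicator end point, unmasking the C8 aldehyde.

Step 9
Reactants: 11 methyl (Z)-2-(bromomethyl)-3-[(4S,5S)-2,2-dimethyl-5-(penta-1,4-dien-2-yl)-1,3-dioxolan-4-yl]prop-2-enoate; 17 methyl 2-ethenyl-4-oxobutanoate
Product: 19 dimethyl (4R,5R)-2-ethenyl-4-hydroxy-6-methylidene-5-[(4S,5S)-2,2-dimethyl-5-(penta-1,4-dien-2-yl)-1,3-dioxolan-4-yl]heptanedioate (both C10 epimers), via allylindium dibromide 18 (not isolated)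
Conditions: In powder (1.5 equiv), 17 (1.5 equiv), THF/H2O (1:1), 23 °C
Reagents that add atoms: indium, [In] (indium of 18)
Why: The indium-mediated Barbier allylation tolerates both esters and should pass through a closed chair-like six-membered transition state in which the (Z)-allylindium delivers C7 to the aldehyde with the aldehyde substituent equatorial (C6 and the new C8 hydroxyl syn in the crotylation sense), while the C6–H bond eclipses the C7=C11 olefin (allylic 1,3-strain with the CH2In group) and the aldehyde adds anti to the C6–O bond, which sets C7 relative to C6.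

Step 10
Reactants: 19 Barbier adduct (C8 alcohol); 20 angelic acid [(Z)-2-methylbut-2-enoic acid]
Product: 21 C8 angelate of 19 (both C10 epimers)
Conditions: 20, 2,4,6-Cl3C6H2COCl, Et3N (1.0 equiv), toluene, 23 °C; filter; filtrate + 19, 75 °C
Reagents that add atoms: none
Why: Yamaguchi-type esterification through the mixed 2,4,6-trichlorobenzoic anhydride, without nucleophilic catalyst or free amine, should acylate the hindered C8 hydroxyl with retention of the (Z)-geometry of the acyl group and block lactonization of O8 onto C12 or C14.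

Step 11
Reactants: 21 C8 angelate with free C11=C13 acrylate
Product: 22 β-sulfonyl ester (C13 p-tolylsulfonyl adduct of 21; mixture at C10 and C11)
Conditions: TolSO2Na (1.5 equiv), AcOH (2 equiv), EtOH, 45 °C
Reagents that add atoms: sodium p-toluenesulfinate, [Na+].Cc1ccc(S(=O)[O-])cc1
Why: Sulfa-Michael addition of the sulfinate to the only unhindered acceptor, the C11=C13 acrylate, masks it as a β-sulfonyl ester that is inert to ruthenium alkylidenes; the new C11 center is uncontrolled and is erased again in step 13.

Step 12
Reactants: 22 β-sulfonyl ester seco-diene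
Product: 23 ten-membered carbocycle with C1=C2 olefin (acetonide, C13 sulfone; mixture at C10, C11 and of olefin geometry)
Conditions: second-generation Hoveyda–Grubbs catalyst RuCl2(H2IMes)(=CH–C6H4-2-OiPr) (10 mol% in two portions), 1,4-benzoquinone (20 mol%), toluene (1 mM, slow addition of 22), 80 °C, argon sparge
Reagents that add atoms: none
Why: Ring-closing olefin metathesis: the ruthenium alkylidene loads on the unhindered monosubstituted allyl terminus (C2), undergoes [2+2] cycloaddition and cycloreversion with the C10 vinyl group (C1) and releases ethylene, whose removal makes the closure irreversible. The closest known reaction type is diene ring-closing metathesis to cyclodecenes and other ten-membered carbocycles. The ring closed is the carbocycle C1–C10, formed from a 1,9-diene with the new C1=C2 olefin inside the ring. No stereocenter is created and none is needed, because both C10 epimers, both C11 epimers and either C1=C2 geometry are accepted and erased in step 13. The selectivity needed is chemoselectivity among the olefins and cyclization over oligomerization: the 1,1-disubstituted C4=C15 and the trisubstituted angelate olefins are too hindered to compete, the C11=C13 acrylate (which would close a six-membered ring onto C1) is absent as its sulfinate adduct, high dilution and the turn imposed by the trans-dioxolane and the C7/C8 branches favour the monomeric ring, and benzoquinone suppresses ruthenium hydride migration of the skipped diene.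

Step 13
Reactants: 23 ten-membered carbocycle with C1=C2 olefin and C13 sulfone
Product: 25 conjugated (E)-C1=C10 enoate with restored C11=C13 acrylate (acetonide), via acrylate 24 (not isolated)
Conditions: DBU (3 equiv), CH2Cl2, 23 °C
Reagents that add atoms: none
Why: Base-mediated isomerization: DBU removes the C10–H (α to the ester and allylic) and the extended enolate is reprotonated at C2, moving the ring olefin into conjugation with C14 and converging all isomers on the thermodynamically preferred (E)-enoate with C9 and C2 cis on the ring, while the same base expels p-toluenesulfinate from C13 by E1cB elimination.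

Step 14
Reactants: 25 conjugated enoate acetonide
Product: 27 CNP0163095.1, via diol 26 (not isolated)
Conditions: aq. HCl (2 M)/THF (1:3), 23 °C; then p-TsOH·H2O (cat.), CH2Cl2, 23 °C
Reagents that add atoms: none
Why: Acid hydrolysis of the isopropylidene acetal frees O5 and O6, and acid-catalysed lactonization of O6 onto the C12 acrylate ester closes the five-membered α-methylene lactone (favoured over the six-membered alternative through O5), trans-fused because C6 and C7 were fixed in steps 1 and 9.

Compound list
1 | dimethyl (4R,5R)-2,2-dimethyl-1,3-dioxolane-4,5-dicarboxylate (from L-tartaric acid) | COC(=O)[C@@H]1OC(C)(C)O[C@H]1C(=O)OC | starting material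
2 | (4R,5R)-5-(methoxycarbonyl)-2,2-dimethyl-1,3-dioxolane-4-carboxylic acid | OC(=O)[C@@H]1OC(C)(C)O[C@H]1C(=O)OC | intermediate
3 | allyltributylstannane | C=CC[Sn](CCCC)(CCCC)CCCC | starting material
4 | methyl (4R,5R)-5-(chlorocarbonyl)-2,2-dimethyl-1,3-dioxolane-4-carboxylate (not isolated) | ClC(=O)[C@@H]1OC(C)(C)O[C@H]1C(=O)OC | intermediate
5 | methyl (4R,5R)-5-(but-3-enoyl)-2,2-dimethyl-1,3-dioxolane-4-carboxylate | C=CCC(=O)[C@@H]1OC(C)(C)O[C@H]1C(=O)OC | intermediate
6 | methyl (4R,5S)-2,2-dimethyl-5-(penta-1,4-dien-2-yl)-1,3-dioxolane-4-carboxylate | C=CCC(=C)[C@@H]1OC(C)(C)O[C@H]1C(=O)OC | intermediate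
7 | (4R,5S)-2,2-dimethyl-5-(penta-1,4-dien-2-yl)-1,3-dioxolane-4-carbaldehyde | C=CCC(=C)[C@@H]1OC(C)(C)O[C@H]1C=O | intermediate
8 | methyl acrylate | C=CC(=O)OC | starting material
9 | methyl 2-{hydroxy[(4S,5S)-2,2-dimethyl-5-(penta-1,4-dien-2-yl)-1,3-dioxolan-4-yl]methyl}prop-2-enoate, both carbinol epimers | C=CCC(=C)[C@@H]1OC(C)(C)O[C@H]1C(O)C(=C)C(=O)OC | intermediate
10 | methanesulfonate of 9 (not isolated) | C=CCC(=C)[C@@H]1OC(C)(C)O[C@H]1C(OS(C)(=O)=O)C(=C)C(=O)OC | intermediate
11 | methyl (Z)-2-(bromomethyl)-3-[(4S,5S)-2,2-dimethyl-5-(penta-1,4-dien-2-yl)-1,3-dioxolan-4-yl]prop-2-enoate | C=CCC(=C)[C@@H]1OC(C)(C)O[C@H]1/C=C(\CBr)C(=O)OC | intermediate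
12 | methyl (E)-but-2-enoate (methyl crotonate) | C/C=C/C(=O)OC | starting material
13 | 1-bromo-3-methylbut-2-ene (prenyl bromide) | CC(C)=CCBr | starting material
14 | lithium 1-methoxybuta-1,3-dien-1-olate (not isolated) | [Li+].[O-]C(OC)=CC=C | intermediate
15 | methyl 2-ethenyl-5-methylhex-4-enoate, racemic | C=CC(CC=C(C)C)C(=O)OC | intermediate
16 | secondary ozonide of 15: methyl 2-[(5,5-dimethyl-1,2,4-trioxolan-3-yl)methyl]but-3-enoate (not isolated) | C=CC(CC1OOC(C)(C)O1)C(=O)OC | intermediate
17 | methyl 2-ethenyl-4-oxobutanoate, racemic | C=CC(CC=O)C(=O)OC | intermediate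
18 | allylindium dibromide derived from 11, simplest formulation (not isolated) | C=CCC(=C)[C@@H]1OC(C)(C)O[C@H]1/C=C(\C[In](Br)Br)C(=O)OC | intermediate
19 | dimethyl (4R,5R)-2-ethenyl-4-hydroxy-6-methylidene-5-[(4S,5S)-2,2-dimethyl-5-(penta-1,4-dien-2-yl)-1,3-dioxolan-4-yl]heptanedioate; C5–C8 configured as in the target, both C10 epimers | C=CCC(=C)[C@@H]1OC(C)(C)O[C@H]1[C@H](C(=C)C(=O)OC)[C@H](O)CC(C=C)C(=O)OC | intermediate
20 | angelic acid, (Z)-2-methylbut-2-enoic acid | C/C=C(/C)C(=O)O | starting material
21 | C8 (Z)-2-methylbut-2-enoate (angelate) of 19, both C10 epimers | C=CCC(=C)[C@@H]1OC(C)(C)O[C@H]1[C@H](C(=C)C(=O)OC)[C@H](OC(=O)/C(C)=C\C)CC(C=C)C(=O)OC | intermediate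
22 | sulfinate adduct of 21: C11 carries H and CH2SO2(p-tolyl) in place of the methylidene; mixture at C10 and C11 | C=CCC(=C)[C@@H]1OC(C)(C)O[C@H]1[C@H](C(CS(=O)(=O)c2ccc(C)cc2)C(=O)OC)[C@H](OC(=O)/C(C)=C\C)CC(C=C)C(=O)OC | intermediate
23 | ring-closed cyclodeca-1,4(15)-diene: C1=C2 ring olefin, C10 CH(CO2Me), C8 angelate, C7 side chain CH(CH2SO2Tol)CO2Me, 5,6-O-isopropylidene; mixture at C10, C11 and of C1=C2 geometry | C=C1CC=CC(C(=O)OC)C[C@@H](OC(=O)/C(C)=C\C)[C@@H](C(CS(=O)(=O)c3ccc(C)cc3)C(=O)OC)[C@@H]2OC(C)(C)O[C@@H]12 | intermediate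
24 | as 23 after loss of sulfinate: C7 side chain C(=CH2)CO2Me, C1=C2 still unconjugated (not isolated) | C=C1CC=CC(C(=O)OC)C[C@@H](OC(=O)/C(C)=C\C)[C@@H](C(=C)C(=O)OC)[C@@H]2OC(C)(C)O[C@@H]12 | intermediate
25 | 5,6-O-isopropylidene seco-lactone of the target: (E)-C1=C10 enoate (C9 and C2 cis), C8 angelate, C7 side chain C(=CH2)CO2Me | C=C1CC/C=C(C(=O)OC)\C[C@@H](OC(=O)/C(C)=C\C)[C@@H](C(=C)C(=O)OC)[C@@H]2OC(C)(C)O[C@@H]12 | intermediate
26 | 5,6-diol corresponding to 25 (not isolated) | C=C1CC/C=C(C(=O)OC)\C[C@@H](OC(=O)/C(C)=C\C)[C@@H](C(=C)C(=O)OC)[C@H](O)[C@H]1O | intermediate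
27 | CNP0163095.1: methyl (5S,6S,7R,8R)-8-angeloyloxy-5-hydroxy-12-oxo-germacra-1(10),4(15),11(13)-trien-12,6-olid-14-oate, C9 and C2 cis on C1=C10 | C=C1C(=O)O[C@H]2[C@H]1[C@H](OC(=O)/C(C)=C\C)C/C(C(=O)OC)=C\CCC(=C)[C@@H]2O | target

Total step count: 14. Longest linear sequence: 12 steps (steps 1–6, then 9–14); steps 7 and 8 make the second fragment.

Steps most likely to fail

Step 12 (ring closure). Intermolecular metathesis may outrun closure of the strained ten-membered ring, ruthenium hydrides may migrate the skipped diene, and one C10 epimer may cyclize too slowly. Fallback: the ring is closed on a different template. Sulfone 22 is first treated with aq. HCl/THF and then p-TsOH, so that the dioxolane is removed and O6 lactonizes onto C12, giving the trans-fused seco-lactone sulfone F1. Its γ-lactone (ring of O, C6, C7, C11, C12) holds the C5 and C8 arms in the arrangement of the natural germacranolide fold. Metathesis of F1 under the conditions of step 12 should then give the cyclodecene lactone sulfone F2. DBU on F2 performs both the olefin migration and the sulfinate elimination and delivers 27 directly. The fallback sets out from 22 and comes back at 27.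

Step 9 (Barbier coupling). The allylindium may undergo 1,4-elimination with loss of the dioxolane oxygen, facial selectivity at C7 may be poor, and the adduct may lactonize prematurely. Fallback: the organometallic is replaced by an isolable allylboron reagent. Bromide 11 is borylated (B2pin2, Pd2(dba)3, DMSO, 23 °C) to the allylboronate F3, which is not prone to elimination. F3 is added to 17 under Sc(OTf)3 catalysis in toluene at −78 to 0 °C, or with a chiral BINOL-derived phosphoric acid if catalyst control of the face is needed. The same closed chair transition state should give 19. The fallback sets out from 11 and comes back at 19.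

Step 10 (angeloylation). The acyl group may isomerize from Z to E, acylation of the hindered hydroxyl may be slow enough to allow lactonization onto C12 or C14, and the 2-vinyl ester may drift into conjugation. Fallback: the (Z)-olefin of the ester is built on the oxygen instead of being transferred. Alcohol 19 is esterified with the unhindered 2-[bis(2,2,2-trifluoroethoxy)phosphoryl]propanoic acid (DCC, DMAP cat., CH2Cl2, 0 °C) to the phosphonate ester F4. Still–Gennari olefination of F4 with acetaldehyde (KN(SiMe3)2, 18-crown-6, THF, −78 °C) then forms the (Z)-2-methylbut-2-enoate and gives 21. The fallback sets out from 19 and comes back at 21.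

Further compounds
F1 | step 12 | seco-lactone sulfone: 5-hydroxy-6,12-olide with C11 CH(CH2SO2Tol), C8 angelate, C4 allyl/methylidene and C10 vinyl ester (mixture at C10 and C11) | C=CCC(=C)[C@H](O)[C@H]1OC(=O)C(CS(=O)(=O)c2ccc(C)cc2)[C@@H]1[C@H](OC(=O)/C(C)=C\C)CC(C=C)C(=O)OC
F2 | step 12 | cyclodecene lactone sulfone: ring-closed F1 with C1=C2 olefin (mixture at C10, C11 and of olefin geometry) | C=C1CC=CC(C(=O)OC)C[C@@H](OC(=O)/C(C)=C\C)[C@H]2C(CS(=O)(=O)c3ccc(C)cc3)C(=O)O[C@@H]2[C@H]1O
F3 | step 9 | allylboronate: methyl 3-[(4S,5S)-2,2-dimethyl-5-(penta-1,4-dien-2-yl)-1,3-dioxolan-4-yl]-2-[(4,4,5,5-tetramethyl-1,3,2-dioxaborolan-2-yl)methyl]prop-2-enoate, olefin geometry as in 11 | C=CCC(=C)[C@@H]1OC(C)(C)O[C@H]1/C=C(\CB2OC(C)(C)C(C)(C)O2)C(=O)OC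
F4 | step 10 | phosphonate ester: C8 2-[bis(2,2,2-trifluoroethoxy)phosphoryl]propanoate of 19 | C=CCC(=C)[C@@H]1OC(C)(C)O[C@H]1[C@H](C(=C)C(=O)OC)[C@H](OC(=O)C(C)P(=O)(OCC(F)(F)F)OCC(F)(F)F)CC(C=C)C(=O)OC
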